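A small charge of Q, 5.00% of the G in the zeta run, has given 5.61 J per Q charged by 52 min. There the J reading stands at 28.1% of the G charged, and its last interval added 0.733% against 10.5% in the first. That flattening is what to watch.

common to all: Q 0.00750 M

| flask | G | E | time |
|---|---|---|---|
| zeta | 0.150 M | 0.300 M |  |
| delta | 0.0600 M | 0.210 M |  |
| alpha | 0.150 M | 0.600 M |  |
| theta | 0.300 M | 0.300 M |  |
| gamma | 0.150 M | 1.00 M | 52 min |

| zeta run: time / min | zeta run: [J] / M | delta run: time / min | delta run: [J] / M | alpha run: time / min | alpha run: [J] / M | theta run: time / min | theta run: [J] / M |
|---|---|---|---|---|---|---|---|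
| 8.7 | 0.0157 | 8.7 | 0.0096 | 8.7 | 0.0265 | 8.7 | 0.0170 |
| 17 | 0.0262 | 17 | 0.0151 | 17 | 0.0458 | 17 | 0.0275 |
| 26 | 0.0331 | 26 | 0.0197 | 26 | 0.0588 | 26 | 0.0364 |
| 35 | 0.0385 | 35 | 0.0217 | 35 | 0.0681 | 35 | 0.0414 |
| 43 | 0.0410 | 43 | 0.0235 | 43 | 0.0724 | 43 | 0.0441 |
| 52 | 0.0421 | 52 | 0.0237 | 52 | 0.0752 | 52 | 0.0454 |

(scatter of a reading: 4 × 10⁻⁴ M)

- the power of [E] that the first rate follows, about the charge of the zeta run; measure it at two percent of G made into J
- the power of [G] that the first rate follows, about the charge of the zeta run; measure it at two percent of G made into J (one fixed amount of J, the same in the runs compared)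
- J in the gamma run at 52 min, as a share of the G charged

- Overall: G + E -> J, with Q as catalyst.
- Constant volume, constant temperature.
- A reading of a species includes what of it is bound.
- An order is taken over about fifteen percent of the charge, up and down.

Two views part over this stall. The forecast says “the catalyst is dying”, and it carries a bending rate law forward. It gives 0.77 in E (range 0.62 to 0.9), 0.22 in G (0.08 to 0.38), and 66% for the gamma run (58% to 74%).

My own reckoning differs: leave the first rate aside and work from where the runs end. At a small share, the share seems to go as E over G. Doubling G in the theta run gives about half the zeta share, and doubling E in the alpha run gives 1.79 times it. At a large share, the curve has to bend below the whole charge.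

A logarithm joins these two ends, and in the zeta run it comes to 0.165. Call this number the reach: the natural log of the G charge over that charge less the last J reading, times the G charge over the E charge.

The alpha run reads 0.174, and the delta run, with E at 0.210 M and G at 0.0600 M, reads 0.144. So across these three runs the reach stands higher where the E charge is higher, though the delta run differs in G as well. A straight line through zeta and alpha gives 0.186 at the gamma charge, and that means 71.1% of G as J, higher than the forecast.

The gamma run gives 71.4%, a reach of 0.188.

    Q + G ⇌ QG, settled at all times (39.60 M⁻¹)
    QG + E ⇌ QGE, settled at all times (0.9070 M⁻¹)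
    QGE → J + Q (1.542 min⁻¹)
    E → Zu (0.03684 min⁻¹)
    J → Ky (0.002880 min⁻¹)

The simulation's E order of 0.87 lies inside the forecast's range around 0.77, so about the zeta charge the forecast's bending law serves for E, while its G order of 0.22 is higher than 0.14. On the theta run, the zeta reach gives 15.2% and the reading is 15.1%. In the gamma run, QGE → J + Q ran while E was there, with 0.907 QGE per QG at the start, and that step hands Q back. E → Zu ran beside it from the start, and over 52 min that step by itself keeps 14.7% of the E charged.

All runs are calculated on assumed constants; scatter was added.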